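## Retrosynthetic overview

1. Rings: A = trioxygenated ring, B = para-linked ring, C = 1,2,3-trisubstituted phenol ring, D = ortho-linked ring. Target 16 ⇐ 15 (two O-methyl groups) ⇐ 14 (two aryl chlorides) ⇐ 13 (aryl bromide in place of the ring A methoxy).
2. 13 ⇐ 11 by oxidative phenol coupling, the way such bis(bibenzyl) macrocycles are thought to arise in nature: the ring B phenol oxygen bonds to an ortho carbon of the oxidised ring A phenol (dienone 12, then reduction). This closes the 17-membered ring.
3. 11 ⇐ 10 ⇐ 9: ortho-dibromination of ring A, after hydrogenation of a bis-stilbene whose ring B arm came from a Heck arylation and whose ring A arm came from a Wittig olefination.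
4. 7 ⇐ 4 + 5; 4 ⇐ 2 + 3 (ring C–O–ring D ether by nucleophilic aromatic substitution); 2 ⇐ o-vanillin 1.
5. Ring order: the four benzene rings are bought; the macrocycle is the only ring formed, in step 7.

Assumption: the target has no stereocentre and no configurationally stable axis or plane is specified, so the single achiral compound drawn is made.

## Route

Step 1
Reactants: 1 o-vanillin (2-hydroxy-3-methoxybenzaldehyde)
Product: 2 2-ethenyl-6-methoxyphenol
Conditions: methyltriphenylphosphonium bromide (2.3 equiv), KOtBu (2.3 equiv), THF, 0 °C to rt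
Reagents that add atoms: methyltriphenylphosphonium bromide, C[P+](c1ccccc1)(c1ccccc1)c1ccccc1.[Br-]
Why: Wittig methylenation, in which the first equivalent of base only forms the inert phenoxide and the excess ylide converts the aldehyde into the styrene.

Step 2
Reactants: 2 2-ethenyl-6-methoxyphenol; 3 2-fluorobenzaldehyde
Product: 4 2-(2-ethenyl-6-methoxyphenoxy)benzaldehyde
Conditions: K2CO3 (2 equiv), DMAc, 120 °C, trace BHT, argon
Reagents that add atoms: none
Why: Nucleophilic aromatic substitution (SNAr), the ortho-formyl group activating the fluoride toward the hindered phenoxide and giving the ring C–O–ring D ether with one aldehyde and one vinyl handle.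

Step 3
Reactants: 4 2-(2-ethenyl-6-methoxyphenoxy)benzaldehyde; 5 (4-benzyloxybenzyl)triphenylphosphonium chloride
Product: 7 1-(benzyloxy)-4-{2-[2-(2-ethenyl-6-methoxyphenoxy)phenyl]ethenyl}benzene (E/Z mixture), via benzylidenephosphorane 6 (not isolated)
Conditions: KOtBu (1.2 equiv), THF, 0 °C to rt
Reagents that add atoms: none
Why: Wittig olefination with a semi-stabilised benzylic ylide attaches ring A to ring D, and the E/Z ratio is immaterial because this double bond is hydrogenated in step 5.

Step 4
Reactants: 7 the stilbene–styrene; 8 4-bromo-2,6-dichlorophenol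
Product: 9 4-[(E)-2-(2-{2-[2-(4-benzyloxyphenyl)ethenyl]phenoxy}-3-methoxyphenyl)ethenyl]-2,6-dichlorophenol
Conditions: Pd(OAc)2 (5 mol %), P(o-tol)3 (15 mol %), Et3N (4 equiv), DMF, 110 °C
Reagents that add atoms: none
Why: Mizoroki–Heck reaction, with oxidative addition only at the C–Br bond of 8 and insertion only at the terminal vinyl group, so ring B arrives already carrying its two ortho chlorines.

Step 5
Reactants: 9 the bis-stilbene benzyl ether
Product: 10 2,6-dichloro-4-[2-(2-{2-[2-(4-hydroxyphenyl)ethyl]phenoxy}-3-methoxyphenyl)ethyl]phenol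
Conditions: H2 (1 atm), 10% Pd/C, EtOAc, rt, stopped after uptake of 3 equiv H2
Reagents that add atoms: none
Why: Catalytic hydrogenation saturates both stilbene double bonds and hydrogenolyses the benzyl ether, while the aryl chlorides are reduced much more slowly when no base is present.

Step 6
Reactants: 10 the dichloro diphenol
Product: 11 2,6-dibromo-4-[2-(2-{2-[2-(3,5-dichloro-4-hydroxyphenyl)ethyl]-6-methoxyphenoxy}phenyl)ethyl]phenol
Conditions: N-bromosuccinimide (2.05 equiv), i-Pr2NH (0.2 equiv), CH2Cl2, 0 °C, dark
Reagents that add atoms: N-bromosuccinimide, O=C1CCC(=O)N1Br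
Why: Amine-catalysed electrophilic ortho-bromination of a phenol, for which only ring A has free ortho positions (those of ring B are chlorinated and the aryl ether rings do not react under these conditions).

Step 7
Reactants: 11 the open-chain dibromophenol–dichlorophenol
Product: 13 macrocyclic bromophenol (ring A: 3-bromo-4-hydroxy-5-aryloxy; ring B: 3,5-dichloro; ring C: 3-methoxy), via macrocyclic bromodienone 12 (not isolated)
Conditions: Tl(NO3)3·3H2O (2.5 equiv), MeOH–CH2Cl2 9:1, 1 mM, −20 to 0 °C; then Zn dust, AcOH, 0 °C to rt
Reagents that add atoms: none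
Why: Biomimetic oxidative phenol coupling by thallium trinitrate oxidation of an o,o'-dihalophenol pair, in which the more easily oxidised dibromophenol of ring A becomes the electrophile, the dichlorophenol oxygen of ring B attacks either of its two equivalent bromine-bearing ortho carbons, and zinc then expels the geminal bromide to rearomatise ring A.

Step 8
Reactants: 13 macrocyclic bromophenol
Product: 14 macrocyclic guaiacol (ring A: 3-methoxy-4-hydroxy-5-aryloxy; ring B: 3,5-dichloro; ring C: 3-methoxy)
Conditions: NaOMe (10 equiv), CuBr (0.5 equiv), DMF–MeOH 4:1, 110 °C, argon; then dilute HCl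
Reagents that add atoms: sodium methoxide, C[O-].[Na+]
Why: Copper-catalysed Ullmann-type methoxylation of an ortho-bromophenoxide, which turns the bromine that steered step 7 into the third oxygen of ring A and leaves the two hindered aryl chlorides alone.

Step 9
Reactants: 14 macrocyclic guaiacol
Product: 15 dechlorinated macrocycle (the target with OMe at ring A C3 and at ring C C3)
Conditions: H2 (1 atm), 10% Pd/C, Et3N (3 equiv), MeOH–EtOAc, rt
Reagents that add atoms: none
Why: Palladium-catalysed hydrodechlorination, made fast by the amine that takes up HCl, with diaryl and methyl ethers untouched.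

Step 10
Reactants: 15 dechlorinated macrocycle
Product: 16 target CNP0290892.0
Conditions: BBr3 (6 equiv), CH2Cl2, −78 °C to rt; then MeOH, H2O
Reagents that add atoms: none
Why: Lewis-acid cleavage of both aryl methyl ethers with BBr3 (diaryl ethers are inert), hydrolysis of the borates releasing the catechol of ring A and the phenol of ring C.

## Compound list

1 | o-vanillin (2-hydroxy-3-methoxybenzaldehyde) | COc1cccc(C=O)c1O | starting material
2 | 2-ethenyl-6-methoxyphenol | COc1cccc(C=C)c1O | intermediate
3 | 2-fluorobenzaldehyde | O=Cc1ccccc1F | starting material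
4 | 2-(2-ethenyl-6-methoxyphenoxy)benzaldehyde | COc1cccc(C=C)c1Oc1ccccc1C=O | intermediate
5 | (4-benzyloxybenzyl)triphenylphosphonium chloride | [Cl-].c1ccc(cc1)COc1ccc(cc1)C[P+](c1ccccc1)(c1ccccc1)c1ccccc1 | starting material
6 | [4-(benzyloxy)benzylidene]triphenylphosphorane (ylide, not isolated) | c1ccc(cc1)COc1ccc(cc1)C=P(c1ccccc1)(c1ccccc1)c1ccccc1 | intermediate
7 | 1-(benzyloxy)-4-{2-[2-(2-ethenyl-6-methoxyphenoxy)phenyl]ethenyl}benzene, E/Z mixture at the stilbene (double-bond geometry left undefined) | COc1cccc(C=C)c1Oc1ccccc1C=Cc1ccc(OCc2ccccc2)cc1 | intermediate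
8 | 4-bromo-2,6-dichlorophenol | Oc1c(Cl)cc(Br)cc1Cl | starting material
9 | 4-[(E)-2-(2-{2-[2-(4-benzyloxyphenyl)ethenyl]phenoxy}-3-methoxyphenyl)ethenyl]-2,6-dichlorophenol (ring A stilbene E/Z) | COc1cccc(/C=C/c2cc(Cl)c(O)c(Cl)c2)c1Oc1ccccc1C=Cc1ccc(OCc2ccccc2)cc1 | intermediate
10 | 2,6-dichloro-4-[2-(2-{2-[2-(4-hydroxyphenyl)ethyl]phenoxy}-3-methoxyphenyl)ethyl]phenol | COc1cccc(CCc2cc(Cl)c(O)c(Cl)c2)c1Oc1ccccc1CCc1ccc(O)cc1 | intermediate
11 | 2,6-dibromo-4-[2-(2-{2-[2-(3,5-dichloro-4-hydroxyphenyl)ethyl]-6-methoxyphenoxy}phenyl)ethyl]phenol | COc1cccc(CCc2cc(Cl)c(O)c(Cl)c2)c1Oc1ccccc1CCc1cc(Br)c(O)c(Br)c1 | intermediate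
12 | macrocyclic 2,6-dibromo-6-aryloxycyclohexa-2,4-dienone (ring A dearomatised, racemic at the C(Br)(OAr) carbon, not isolated) | O=C1C(Br)=CC2=CC1(Br)Oc1c(Cl)cc(cc1Cl)CCc1cccc(OC)c1Oc1ccccc1CC2 | intermediate
13 | macrocyclic bromophenol: target skeleton with Br at ring A C3, Cl at ring B C3 and C5, OMe at ring C C3 | Brc1cc2cc(c1O)Oc1c(Cl)cc(cc1Cl)CCc1cccc(OC)c1Oc1ccccc1CC2 | intermediate
14 | macrocyclic guaiacol: as 13 with OMe in place of Br | COc1cc2cc(c1O)Oc1c(Cl)cc(cc1Cl)CCc1cccc(OC)c1Oc1ccccc1CC2 | intermediate
15 | dechlorinated macrocycle: target with OMe at ring A C3 and ring C C3 | COc1cc2cc(c1O)Oc1ccc(cc1)CCc1cccc(OC)c1Oc1ccccc1CC2 | intermediate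
16 | CNP0290892.0 | Oc1cc2cc(c1O)Oc1ccc(cc1)CCc1cccc(O)c1Oc1ccccc1CC2 | target

## Step count and risk

Total step count: 10. Longest linear sequence: 10 steps (1 to 16).

The three steps most likely to fail:

**Step 7, the oxidative macrocyclisation.** Methanol can attack the oxidised ring A at the para carbon, ring B can be oxidised in the wrong sense, and intermolecular coupling competes, so a yield of 20–45% at high dilution is a realistic expectation. Para-quinol ethers are returned to 11 by the zinc treatment and can be recycled. The fallback sets out from 11 and comes back at 13 without any new compound. It replaces the oxidative dearomatisation by a copper-mediated intramolecular Ullmann etherification (CuBr·SMe2, Cs2CO3, pyridine, 120 °C, 1 mM). The ring B dichlorophenoxide displaces one of the two equivalent bromides of ring A. This uses the same ortho-bromophenoxide electrophile that is methoxylated in step 8, but the nucleophile is weak, so this is a backup only.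

**Step 8, the copper-catalysed methoxylation.** The bromide sits on an electron-rich, hindered macrocyclic phenoxide, and reductive debromination is the usual side reaction. The fallback sets out from 13 and comes back at 16. Exhaustive hydrodehalogenation (H2, Pd/C, Et3N, MeOH) removes the bromine and both chlorines and gives the halogen-free macrocyclic phenol F1. Magnesium-mediated ortho-formylation (MgCl2, Et3N, paraformaldehyde, MeCN, reflux) then puts a formyl group on the only free ortho position of the ring A phenol, giving the macrocyclic salicylaldehyde F2. Dakin oxidation (H2O2, aqueous NaOH, THF) converts the aldehyde into the hydroxyl of the ring A catechol, giving the ring C mono-methyl ether F3. BBr3 under the conditions of step 10 then gives 16. This introduces the oxygen by C–H functionalisation instead of C–Br substitution and makes step 9 unnecessary.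

**Step 5, hydrogenation in the presence of the 2,6-dichlorophenol.** Partial loss of chlorine on Pd/C would remove the ortho blocking groups that step 7 needs. The fallback sets out from 9 and comes back at 10. Diimide, generated from p-toluenesulfonyl hydrazide and NaOAc in refluxing aqueous DME, reduces both double bonds without touching C–Cl or the benzyl ether and gives the saturated benzyl ether F4. BCl3 with pentamethylbenzene in CH2Cl2 at −78 °C then removes the benzyl group selectively, leaving the aryl methyl ether, and gives 10.

Further compounds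
F0 | step 7 | none | none
F1 | step 8 | halogen-free macrocyclic phenol (ring A: 4-hydroxy-3-aryloxy; ring C: 3-methoxy) | Oc1ccc2cc1Oc1ccc(cc1)CCc1cccc(OC)c1Oc1ccccc1CC2
F2 | step 8 | macrocyclic salicylaldehyde (F1 with CHO at the free ortho position of the ring A phenol) | O=Cc1cc2cc(c1O)Oc1ccc(cc1)CCc1cccc(OC)c1Oc1ccccc1CC2
F3 | step 8 | ring C mono-methyl ether of the target (ring A catechol free) | Oc1cc2cc(c1O)Oc1ccc(cc1)CCc1cccc(OC)c1Oc1ccccc1CC2
F4 | step 5 | 4-[2-(2-{2-[2-(4-benzyloxyphenyl)ethyl]phenoxy}-3-methoxyphenyl)ethyl]-2,6-dichlorophenol | COc1cccc(CCc2cc(Cl)c(O)c(Cl)c2)c1Oc1ccccc1CCc1ccc(OCc2ccccc2)cc1
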